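All runs were computed with made-up constants; scatter was added.

A leftover runs through the beta run, the flask followed so far: substrate and target do not add up to the charge, and the gap grows from 9.20% at 0.667 min to 22.3% at 1.33 min and 45.8% at 3.00 min.

| flask | substrate | free enzyme | temperature | remark | time |
|---|---|---|---|---|---|
| beta | 0.034 M | 34 µM | 30 °C | the very flask that is asked about, followed so far |  |
| alpha | 0.034 M | 23 µM | 15 °C | run made earlier |  |
| flask | 0.034 M | 34 µM | 30 °C |  | 4.0 min |

- beta (time / min: target / %, substrate / %): 0.250: 10.7, 87.5; 0.667: 20.7, 70.1; 1.33: 24.0, 53.7; 3.00: 19.0, 35.2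
- alpha (time / min: target / %, substrate / %): 0.667: 7.2, 92.2; 1.33: 12.3, 83.6; 2.00: 17.0, 74.8; 3.00: 22.5, 65.1

(readings scatter by 0.5 percentage points)

- target, in percent of the substrate first charged, at 4.0 min
- what to do for the largest gain in target; "none" if nothing gains more than 2 percentage points (teal / violet / green / amber / none)
- target present, with what was taken out counted in, in percent of the substrate first charged, after violet
- target present, with what was taken out counted in, in percent of the substrate first charged, after amber

- teal: at 4.0 min add free enzyme, 100% of the amount charged, then wait 4.0 min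
- violet: at 4.0 min take out 90% of the target then present, then wait 4.0 min
- green: at 4.0 min raise the temperature by 20 K, then wait 4.0 min
- amber: change nothing and wait 4.0 min more

- target taken out counts as made
- what was read earlier has a scatter of 0.5 percentage points, one standard deviation
- additions bring no volume worth counting

What does the gap follow? Divided by the target share, its growth falls from 0.884 min⁻¹ to 0.655 min⁻¹. Divided by target share times substrate share, it gives 1.43 min⁻¹ and then 1.47 min⁻¹, a second-order pattern. This second figure is the wastage constant: growth of the gap per minute over the product of the target and substrate shares.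

How is the gap shared out? The target-to-substrate ratio in beta reads 0.295, 0.447, 0.540, and its rise is flattening, so this reckoning holds it at 0.540.

Going forward from the last beta reading, the constant gives a gap of 55.6% at 4.0 min, hence target 15.5% and substrate 28.8%. Put back as mean shares, these give a gap of 53.9%, target 16.1% and substrate 29.9%.

Which option then? Removal banks 14.5% and leaves a ratio of 0.0540, less than the held 0.540, so target can re-form from substrate. The same two rounds give about 23.4%. Heat looks bad: alpha, at 15 °C and with 23 µM of free enzyme, reads a constant of 0.304 min⁻¹, less than the 1.47 min⁻¹ read in beta.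

The forecast gives 16% (14% to 18%), chooses violet, and puts violet at 18% (15.5% to 20.5%) and amber at 11.5% (8% to 14.5%), with target “still declining, since loss exceeds supply”. The reckoning here stands above its violet figure.

The flask gives 16.3%; violet gains 6.4 percentage points, reaching 22.7%, against 10.2% after amber.

    complex ⇌ free enzyme + target (K = 0.0113 M, k = 15.5 s⁻¹, Ea = 66.0 kJ mol⁻¹, ΔH = 15.0 kJ mol⁻¹)
    substrate + target → side product (k = 0.361 M⁻¹ s⁻¹, Ea = 61.0 kJ mol⁻¹)
    substrate + free enzyme ⇌ complex (K = 51.0 M⁻¹, k = 5630 M⁻¹ s⁻¹, Ea = 14.0 kJ mol⁻¹, ΔH = −35.0 kJ mol⁻¹)
    free enzyme → unfolded enzyme (k = 1.69 × 10⁻⁵ s⁻¹, Ea = 238 kJ mol⁻¹)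
    (constants at 30 °C)

Side product stands at 54.2% at 4.00 min, each one counted as two in that percentage. The wastage constant, applied to the mean shares of this flask from 2.00 min on, gives 21 points against a side-product rise of 20 points. For the neighbour read at 2.50 min, taken from the one left until 1.00 min, it gives 24 points against 24 points.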